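**Assumption:** arthonioic acid has no stereocentre or stereogenic axis, so it is achiral and needs no stereocontrol; N-methoxy-N-methylhexanamide is taken as a catalogue reagent.

## Retrosynthetic overview

1. Target ← fully masked depside (two 4-methoxybenzyl ethers on ring A, one tert-butyl ester on ring B) by a single acidolysis.
2. Key disconnection: the depside C(aryl)–O bond at C4 of ring B, made by nickel-catalysed, triplet-sensitised coupling of the ring A carboxylic acid with the ring B aryl iodide. The acyl group is never activated, so the ketone enol cannot close to an isocoumarin.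
3. Ring B iodide ← 2-methoxy-6-methylbenzoic acid: tert-butyl ester, sterically controlled C–H borylation/iodination at C4, then lateral lithiation and acylation with the hexanoyl Weinreb amide.
4. Ring A acid ← ethyl orsellinate: bis-4-methoxybenzyl protection, the same lateral acylation, then saponification.
5. No ring is formed: both benzene rings are bought. Ring B is elaborated first, ring A second, then the two are joined.

## Route

Step 1
Reactants: 1 2-methoxy-6-methylbenzoic acid
Product: 2 tert-butyl 2-methoxy-6-methylbenzoate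
Conditions: Cl3CC(=NH)OtBu (2 equiv), BF3·OEt2 (10 mol%), CH2Cl2/cyclohexane 1:2, rt, 16 h
Reagents that add atoms: tert-butyl 2,2,2-trichloroacetimidate, CC(C)(C)OC(=N)C(Cl)(Cl)Cl
Why: Acid-catalysed O-tert-butylation of the carboxylic acid by the imidate (trichloroacetimidate esterification) alkylates at oxygen, so the di-ortho hindrance of the acyl carbon does not matter.

Step 2
Reactants: 2 tert-butyl 2-methoxy-6-methylbenzoate
Product: 4 tert-butyl 4-iodo-2-methoxy-6-methylbenzoate, via pinacol arylboronate 3 (not isolated)
Conditions: [Ir(OMe)(cod)]2 (1.5 mol%), dtbbpy (3 mol%), B2pin2 (1.0 equiv), THF, 80 °C; evaporate; then CuI (copper monoiodide, 10 mol%), 1,10-phenanthroline (20 mol%), KI (1.5 equiv), MeOH/H2O 4:1, air, 80 °C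
Reagents that add atoms: bis(pinacolato)diboron, CC1(C)OB(OC1(C)C)B1OC(C)(C)C(C)(C)O1; potassium iodide, [K+].[I-]
Why: Iridium-catalysed C–H borylation is sterically governed, so only C4–H (the one ring hydrogen with no ortho substituent) reacts, and copper-catalysed aerobic iododeboronation then replaces boron by iodine at that carbon under neutral conditions that spare the tert-butyl ester.

Step 3
Reactants: 4 tert-butyl 4-iodo-2-methoxy-6-methylbenzoate; 5 N-methoxy-N-methylhexanamide
Product: 6 tert-butyl 4-iodo-2-methoxy-6-(2-oxoheptyl)benzoate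
Conditions: LiN(iPr)2 (commercial solution, 1.1 equiv), THF, −78 °C, 30 min; then 5 (1.3 equiv), −78 to −40 °C; AcOH quench
Reagents that add atoms: none
Why: Lateral (benzylic) lithiation of the ortho-toluate gives an ester-stabilised benzylic anion, and Weinreb ketone synthesis stops at the chelated tetrahedral adduct so the ketone appears only on quench; the amide base does not exchange the aryl iodide at −78 °C.

Step 4
Reactants: 7 ethyl 2,4-dihydroxy-6-methylbenzoate (ethyl orsellinate)
Product: 8 ethyl 2,4-bis[(4-methoxyphenyl)methoxy]-6-methylbenzoate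
Conditions: 4-MeOC6H4CH2Cl (2.5 equiv), K2CO3 (3 equiv), DMF, 70 °C
Reagents that add atoms: 4-methoxybenzyl chloride, COc1ccc(CCl)cc1
Why: Williamson ether synthesis on both phenols; heating in DMF overcomes the hydrogen bond that holds the 2-OH to the ester.

Step 5
Reactants: 8 ethyl 2,4-bis[(4-methoxyphenyl)methoxy]-6-methylbenzoate; 5 N-methoxy-N-methylhexanamide
Product: 9 ethyl 2,4-bis[(4-methoxyphenyl)methoxy]-6-(2-oxoheptyl)benzoate
Conditions: LiN(iPr)2 (commercial solution, 1.2 equiv), THF, −78 °C; then 5 (1.3 equiv), −78 to −40 °C; AcOH quench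
Reagents that add atoms: none
Why: The same lateral lithiation/Weinreb acylation as in step 3, well established for 2,4-dialkoxy-6-methylbenzoates; the benzylic ethers are inert to the amide base at −78 °C.

Step 6
Reactants: 9 ethyl 2,4-bis[(4-methoxyphenyl)methoxy]-6-(2-oxoheptyl)benzoate
Product: 10 2,4-bis[(4-methoxyphenyl)methoxy]-6-(2-oxoheptyl)benzoic acid
Conditions: KOH (5 equiv), EtOH/H2O 3:1, 75 °C; then 1 M HCl to pH 3 at 0 °C
Reagents that add atoms: potassium hydroxide, [K+].[OH-]
Why: Saponification of the ethyl ester with excess hydroxide gives the carboxylate, which is inert to further base chemistry, and cold mild acidification returns the keto acid without dehydrative lactonisation.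

Step 7
Reactants: 10 2,4-bis[(4-methoxyphenyl)methoxy]-6-(2-oxoheptyl)benzoic acid; 6 tert-butyl 4-iodo-2-methoxy-6-(2-oxoheptyl)benzoate
Product: 11 tert-butyl 4-({2,4-bis[(4-methoxyphenyl)methoxy]-6-(2-oxoheptyl)benzoyl}oxy)-2-methoxy-6-(2-oxoheptyl)benzoate
Conditions: 10 (1.3 equiv) pre-stirred with Cs2CO3 (0.65 equiv) in DMF; then 6 (1.0 equiv), Ni(cod)2 (10 mol%), dtbbpy (12 mol%), Ir(ppy)3 (2 mol%), 4 Å MS, DMF (0.1 M), 450 nm LEDs, 25 °C, 12–24 h
Reagents that add atoms: none
Why: Proposed new method: a depside C(aryl)–O bond is made by nickel-catalysed, triplet-sensitised O-arylation of a di-ortho-substituted benzoate; oxidative addition of the unhindered, ester-activated C4–I bond of 6 to zerovalent nickel/dtbbpy gives an aryl nickel iodide (divalent nickel), iodide/carboxylate exchange with the caesium salt of 10 gives the aryl nickel carboxylate, and triplet energy transfer from photoexcited Ir(ppy)3 drives C–O reductive elimination back to zerovalent nickel; because the carboxylate acts only as an O-nucleophile its acyl carbon is never electrophilic, so the ketone enol cannot close to the isocoumarin that threatens acyl-activation couplings of 2-(2-oxoalkyl)benzoic acids, and no base stronger than a carboxylate is present to enolise the product; the closest known reaction type is nickel/photosensitiser esterification of aryl bromides with simple carboxylic acids, not yet shown for hindered ortho-alkoxy keto benzoic acids, for such aryl iodides or for depsides.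

Step 8
Reactants: 11 tert-butyl 4-({2,4-bis[(4-methoxyphenyl)methoxy]-6-(2-oxoheptyl)benzoyl}oxy)-2-methoxy-6-(2-oxoheptyl)benzoate
Product: 12 arthonioic acid, 4-{[2,4-dihydroxy-6-(2-oxoheptyl)benzoyl]oxy}-2-methoxy-6-(2-oxoheptyl)benzoic acid
Conditions: TFA/CH2Cl2 1:4, anisole (10 equiv), 0 °C, 1 h; evaporate cold from toluene
Reagents that add atoms: none
Why: Acidolysis (SN1/E1) ionises the di-ortho-substituted tert-butyl ester to isobutene and the two aryl 4-methoxybenzyl ethers to a benzylic cation that anisole traps by Friedel–Crafts alkylation, while the methyl ether, both ketones and the depside ester should tolerate cold dilute acid for this short time.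

## Compound list

1 | 2-methoxy-6-methylbenzoic acid | COc1cccc(C)c1C(=O)O | starting material
2 | tert-butyl 2-methoxy-6-methylbenzoate | COc1cccc(C)c1C(=O)OC(C)(C)C | intermediate
3 | tert-butyl 2-methoxy-6-methyl-4-(4,4,5,5-tetramethyl-1,3,2-dioxaborolan-2-yl)benzoate | COc1cc(B2OC(C)(C)C(C)(C)O2)cc(C)c1C(=O)OC(C)(C)C | intermediate
4 | tert-butyl 4-iodo-2-methoxy-6-methylbenzoate | COc1cc(I)cc(C)c1C(=O)OC(C)(C)C | intermediate
5 | N-methoxy-N-methylhexanamide | CCCCCC(=O)N(C)OC | starting material
6 | tert-butyl 4-iodo-2-methoxy-6-(2-oxoheptyl)benzoate | CCCCCC(=O)Cc1cc(I)cc(OC)c1C(=O)OC(C)(C)C | intermediate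
7 | ethyl 2,4-dihydroxy-6-methylbenzoate | CCOC(=O)c1c(C)cc(O)cc1O | starting material
8 | ethyl 2,4-bis[(4-methoxyphenyl)methoxy]-6-methylbenzoate | CCOC(=O)c1c(C)cc(OCc2ccc(OC)cc2)cc1OCc1ccc(OC)cc1 | intermediate
9 | ethyl 2,4-bis[(4-methoxyphenyl)methoxy]-6-(2-oxoheptyl)benzoate | CCCCCC(=O)Cc1cc(OCc2ccc(OC)cc2)cc(OCc2ccc(OC)cc2)c1C(=O)OCC | intermediate
10 | 2,4-bis[(4-methoxyphenyl)methoxy]-6-(2-oxoheptyl)benzoic acid | CCCCCC(=O)Cc1cc(OCc2ccc(OC)cc2)cc(OCc2ccc(OC)cc2)c1C(=O)O | intermediate
11 | tert-butyl 4-({2,4-bis[(4-methoxyphenyl)methoxy]-6-(2-oxoheptyl)benzoyl}oxy)-2-methoxy-6-(2-oxoheptyl)benzoate | CCCCCC(=O)Cc1cc(OCc2ccc(OC)cc2)cc(OCc2ccc(OC)cc2)c1C(=O)Oc1cc(CC(=O)CCCCC)c(C(=O)OC(C)(C)C)c(OC)c1 | intermediate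
12 | arthonioic acid | CCCCCC(=O)Cc1cc(O)cc(O)c1C(=O)Oc1cc(CC(=O)CCCCC)c(C(=O)O)c(OC)c1 | target

## Step count

Total steps: 8. Longest linear sequence: 5 steps (steps 1, 2, 3, 7, 8 or steps 4, 5, 6, 7, 8).

## Steps most likely to fail, with fallbacks

**Step 7 (the new coupling).** The hindered carboxylate may exchange or reductively eliminate slowly. The photocatalyst may reduce the aryl iodide directly, giving the de-iodinated arene. The product depside can lose its ring B phenol by base-triggered enol-lactonisation if the reaction runs long. The fallback uses known chemistry and makes the ester bond the classical way. It sets out from 6, which undergoes Miyaura borylation (PdCl2(dppf), B2pin2, KOAc, dioxane, 80 °C) to tert-butyl 2-methoxy-6-(2-oxoheptyl)-4-(4,4,5,5-tetramethyl-1,3,2-dioxaborolan-2-yl)benzoate F2. Oxidation of F2 with H2O2/NaHCO3 in THF/H2O at 0 °C gives the phenol tert-butyl 4-hydroxy-2-methoxy-6-(2-oxoheptyl)benzoate F3. Steglich esterification of F3 with acid 10 (DCC, catalytic DMAP, CH2Cl2, 0 °C, base kept lean to limit lactonisation of the activated acid) rejoins the route at 11.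

**Step 8 (global acidolysis).** Acid may promote enol-lactonisation with loss of ring B, dehydrative lactonisation of the ring B keto acid, or C-benzylation of the freed resorcinol ring by the 4-methoxybenzyl cation. The fallback separates the two unmaskings and generates no benzylic cation. It sets out from 11, whose two benzylic ethers are removed by neutral hydrogenolysis (H2, Pd/C, EtOAc, rt) to give tert-butyl 4-{[2,4-dihydroxy-6-(2-oxoheptyl)benzoyl]oxy}-2-methoxy-6-(2-oxoheptyl)benzoate F4. The tert-butyl ester of F4 is then cleaved with a Lewis acid (ZnBr2, CH2Cl2, rt), arriving at 12.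

**Step 6 (saponification of the keto ester).** Under hot hydroxide the ketone enolate on the pentyl side can attack the ester in a Claisen-type ring closure to a naphthalene-1,3-diol, and the hindered ester may hydrolyse slowly. The fallback reverses the order so that no ketone ever meets hydroxide. It sets out from 8, which is saponified first (KOH, DMSO/H2O, 100 °C) to 2,4-bis[(4-methoxyphenyl)methoxy]-6-methylbenzoic acid F1. F1 is converted to its carboxylate/benzylic dianion with LiN(iPr)2 (2.3 equiv, THF, −78 to 0 °C) and acylated with 5 at −78 °C. A cold mild acid quench delivers 10 directly, where the route resumes.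

## Further compounds

F1 | step 6 | 2,4-bis[(4-methoxyphenyl)methoxy]-6-methylbenzoic acid | Cc1cc(OCc2ccc(OC)cc2)cc(OCc2ccc(OC)cc2)c1C(=O)O
F2 | step 7 | tert-butyl 2-methoxy-6-(2-oxoheptyl)-4-(4,4,5,5-tetramethyl-1,3,2-dioxaborolan-2-yl)benzoate | CCCCCC(=O)Cc1cc(B2OC(C)(C)C(C)(C)O2)cc(OC)c1C(=O)OC(C)(C)C
F3 | step 7 | tert-butyl 4-hydroxy-2-methoxy-6-(2-oxoheptyl)benzoate | CCCCCC(=O)Cc1cc(O)cc(OC)c1C(=O)OC(C)(C)C
F4 | step 8 | tert-butyl 4-{[2,4-dihydroxy-6-(2-oxoheptyl)benzoyl]oxy}-2-methoxy-6-(2-oxoheptyl)benzoate | CCCCCC(=O)Cc1cc(O)cc(O)c1C(=O)Oc1cc(CC(=O)CCCCC)c(C(=O)OC(C)(C)C)c(OC)c1
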